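**Retrosynthetic overview**
- The strategy rests on the 1,4-diketone C9(=O)–C10–C11–C1(=O): its central bond C10–C11 is one edge of the cyclobutane C4–C5–C11–C10 (ring C), which joins the cyclohexenone (ring A: C1, C2, C3, C4, C5, C11) to the seven-membered ring (ring B: C4 to C10). That bond is cut oxidatively, back to the bis(silyl enol ether) of a cis-fused bicyclo[5.4.0] enedione.
- The C9 senecioate comes from acylation; the C7 tiglate and the trans C9 carbinol come together from an Evans–Tishchenko reaction on the 7-hydroxy-9-ketone.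
- The C9=C10 enol ether comes from 1,4-hydrosilylation of a C9(=O)–C10(=CH2) enone, made from a C10 ketone by methylenation and allylic oxidation; the C1=C11 dienol ether comes from kinetic enolisation.
- Ring A comes from a Diels–Alder reaction of a 2-silyloxypenta-1,3-diene with (5R)-5-silyloxy-4,4-dimethylcyclohept-2-enone (sets the cis C4/C5 fusion), followed by Saegusa–Ito oxidation.
- Ring B comes first: iridium-catalysed tert-prenylation of hex-5-en-1-ol (sets C7, builds C6), ring-closing metathesis, allylic oxidation. Ring order: B (step 3), A (step 6), C (step 12).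

Key step: step 12

Remark on locants: C1(=O)–C2=C3(Me)–C4–C5–C6(Me2)–C7(O)–C8–C9(O)–C10(Me)–C11–C1, with cross-ring bonds C4–C10 and C5–C11, is used for every bicyclic and tricyclic compound.
Remark on transient centres: the SEGPHOS antipode in step 1 is the one that gives the 4R carbinol; C3 in 9 and 10 (drawn as the endo epimer) and C9 in 12 (epimer mixture) are erased in steps 8 and 9.

Step 1
Reactants: 1 hex-5-en-1-ol; 2 3-methylbuta-1,2-diene
Product: 3 (4R)-3,3-dimethylnona-1,8-dien-4-ol
Conditions: [Ir(cod)Cl]2 (2.5 mol %), SEGPHOS (5 mol %), 4-cyano-3-nitrobenzoic acid (10 mol %), Cs2CO3 (20 mol %), toluene, 60 °C, sealed tube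
Reagents that add atoms: none
Why: Iridium-catalysed transfer-hydrogenative tert-prenylation: the alcohol is dehydrogenated in situ to the aldehyde, hydrometallation of the allene gives a 1,1-dimethylallyl iridium species that adds through a closed transition state, so the chiral ligand sets C7 as R while the quaternary C6 is built in the same event.

Step 2
Reactants: 3 (4R)-3,3-dimethylnona-1,8-dien-4-ol
Product: 4 tert-butyl{[(4R)-3,3-dimethylnona-1,8-dien-4-yl]oxy}dimethylsilane
Conditions: TBSOTf, 2,6-lutidine, CH2Cl2, 0 °C
Reagents that add atoms: tert-butyldimethylsilyl triflate, CC(C)(C)[Si](C)(C)OS(=O)(=O)C(F)(F)F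
Why: Silyl ether formation with the triflate, which is reactive enough for a neopentyl-type secondary alcohol; the stereocentre is not touched.

Step 3
Reactants: 4 tert-butyl{[(4R)-3,3-dimethylnona-1,8-dien-4-yl]oxy}dimethylsilane
Product: 5 tert-butyl{[(1R)-2,2-dimethylcyclohept-3-en-1-yl]oxy}dimethylsilane
Conditions: second-generation Grubbs catalyst RuCl2(=CHPh)(H2IMes)(PCy3) (5 mol %), CH2Cl2 (5 mM), 40 °C
Reagents that add atoms: none
Why: Ring-closing metathesis closes ring B as a cycloheptene (C4=C5); the catalyst loads on the unhindered terminal alkene and closes onto the vinyl group next to C6, with loss of ethene.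

Step 4
Reactants: 5 tert-butyl{[(1R)-2,2-dimethylcyclohept-3-en-1-yl]oxy}dimethylsilane
Product: 6 (5R)-5-(tert-butyldimethylsilyloxy)-4,4-dimethylcyclohept-2-en-1-one
Conditions: Rh2(cap)4 (1 mol %), t-BuOOH (5 equiv), K2CO3 (0.5 equiv), CH2Cl2, rt
Reagents that add atoms: tert-butyl hydroperoxide, CC(C)(C)OO
Why: Dirhodium caprolactamate/hydroperoxide allylic oxidation: C10 is the only allylic CH2 (the other allylic carbon C6 is quaternary) and the allyl radical should be captured at this unhindered terminus, giving the C10 enone after Kornblum–DeLaMare collapse of the peroxide.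

Step 5
Reactants: 7 (E)-pent-3-en-2-one
Product: 8 (E)-2-(tert-butyldimethylsilyloxy)penta-1,3-diene
Conditions: TBSOTf, Et3N, CH2Cl2, 0 °C; distillation
Reagents that add atoms: tert-butyldimethylsilyl triflate, CC(C)(C)[Si](C)(C)OS(=O)(=O)C(F)(F)F
Why: Soft enolisation and O-silylation of the methyl ketone gives the cross-conjugated 2-silyloxy diene with the E alkene unchanged.

Step 6
Reactants: 6 (5R)-5-(tert-butyldimethylsilyloxy)-4,4-dimethylcyclohept-2-en-1-one; 8 (E)-2-(tert-butyldimethylsilyloxy)penta-1,3-diene
Product: 9 cis-fused cycloadduct (7-OTBS; C10 ketone; ring A as the C1=C2 TBS enol ether; 3-methyl cis to C10)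
Conditions: Tf2NH (10 mol %), 8 (2 equiv), CH2Cl2, −78 → −40 °C; Et3N quench
Reagents that add atoms: none
Why: Silyl-triflimide-catalysed Diels–Alder reaction (concerted or double Mukaiyama–Michael) of a silyloxy diene with a hindered enone: the nucleophilic CH2 terminus (C11) bonds to the β-carbon C5 and the methyl-bearing terminus to C4, addition across the ring alkene gives the cis C4/C5 fusion, and the diene should approach anti to the pseudoaxial C6 methyl that lies on the side of the C7 silyloxy group, placing H4 and H5 syn to that oxygen.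

Step 7
Reactants: 9 cis-fused cycloadduct
Product: 10 10-methylene analogue of 9 (C10=CH2; ring A still the C1=C2 TBS enol ether)
Conditions: Cp2TiMe2 (3 equiv), toluene, 65 °C, dark
Reagents that add atoms: dimethyltitanocene, C[Ti](C)(C1C=CC=C1)C1C=CC=C1
Why: Petasis methylenation by a non-basic titanium carbene converts the hindered, epimerisable C10 ketone into the exocyclic alkene without disturbing C4 or the silyl enol ether.

Step 8
Reactants: 10 10-methylene analogue of 9
Product: 11 7-OTBS 10-methylene ring A enone (C1 ketone, C2=C3)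
Conditions: Pd(OAc)2 (1.1 equiv), MeCN, 40 °C
Reagents that add atoms: none
Why: Saegusa–Ito oxidation: the regiodefined C1=C2 silyl enol ether gives a palladium enolate at C2 whose only β-hydrogen is on C3, so the C2=C3 enone with the C3 methyl forms and the C3 stereocentre is erased.

Step 9
Reactants: 11 7-OTBS 10-methylene ring A enone
Product: 13 7-OTBS 10-methylene-2-ene-1,9-dione, via C9 allylic alcohol 12 (not isolated)
Conditions: SeO2 (0.5 equiv), t-BuOOH (3 equiv), CH2Cl2, rt; work-up; then Dess–Martin periodinane, CH2Cl2, 0 °C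
Reagents that add atoms: selenium dioxide, O=[Se]=O; tert-butyl hydroperoxide, CC(C)(C)OO
Why: Selenium dioxide allylic hydroxylation (ene reaction then [2,3] shift) of a 1,1-disubstituted alkene prefers the ring CH2 (C9) over the methine C4 and leaves the electron-poor enone alkene alone, and Dess–Martin oxidation of the epimeric alcohols converges on the C9(=O)–C10(=CH2) enone, which is used without delay.

Step 10
Reactants: 13 7-OTBS 10-methylene-2-ene-1,9-dione
Product: 14 C9=C10 triethylsilyl enol ether (ring A enone intact)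
Conditions: Et3SiH (1.1 equiv), RhCl(PPh3)3 (2 mol %), toluene, 50 °C
Reagents that add atoms: triethylsilane, CC[SiH](CC)CC
Why: Rhodium-catalysed 1,4-hydrosilylation with a monohydrosilane puts hydride on the terminal CH2 and silicon on O9, giving the tetrasubstituted C9=C10 enol ether regiospecifically (the C10 methyl is created here), while the β,β-disubstituted ring A enone reacts much more slowly.

Step 11
Reactants: 14 C9=C10 triethylsilyl enol ether
Product: 15 bis(triethylsilyl enol ether) (C9=C10; C1=C11 with C2=C3; 7-OTBS)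
Conditions: LiN(i-Pr)2 (1.2 equiv), THF, −78 °C; Et3SiCl, −78 → 0 °C; non-aqueous work-up
Reagents that add atoms: chlorotriethylsilane, CC[Si](Cl)(CC)CC
Why: Kinetic deprotonation of the enone at the α′ carbon C11 and O-silylation gives the cross-conjugated dienol ether; C4 stays protonated, so the cis fusion is kept.

Step 12
Reactants: 15 bis(triethylsilyl enol ether)
Product: 16 (7R)-7-(tert-butyldimethylsilyloxy)longipin-2-ene-1,9-dione
Conditions: constant-current electrolysis (2.2 F/mol), undivided cell, reticulated vitreous carbon anode, Pt cathode, Et4NOTs (0.1 M), 2,6-lutidine (4 equiv), CH2Cl2/(CF3)2CHOH 4:1, 3 mM, −20 °C; then aq. NaHCO3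
Reagents that add atoms: none
Why: Proposed new method: one-electron oxidation of the electron-rich tetrasubstituted C9=C10 silyl enol ether gives a radical cation that is electrophilic at C10, the nucleophilic C11 terminus of the C1 dienol ether (held 1,3-syn to it across the cis C4–C5 fusion) adds to it, and a second electron transfer with loss of both silyl groups to hexafluoroisopropanol leaves the C9 and C1 ketones (oxidation of the dienol ether first leads to the same bond). The closest known reaction types are intramolecular anodic couplings of enol-ether radical cations with enol ethers or allylsilanes and oxidative couplings of bis(silyl enol ethers) or dienolates with (NH4)2Ce(NO3)6, CuCl2 or Fe(acac)3, which so far close five- and six-membered rings. The one ring closed is the cyclobutane C4–C5–C11–C10, by 4-exo-trig attack of C11 on C10. Both new stereocentres, quaternary C10 and C11, are fixed by the existing cis C4/C5 fusion, since only the mutually facing sides of the two enol ethers can bond and the bicyclo[3.1.1] frame allows one relative configuration. The step needs C10–C11 coupling to beat dimerisation, solvent capture and oxidative aromatisation of ring A; the regiodefined enol ethers from steps 10 and 11, millimolar dilution, a weakly nucleophilic medium and low temperature are meant to secure this, and the product cannot re-open by enolisation because C10 is quaternary and C11 a bridgehead.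

Step 13
Reactants: 16 (7R)-7-(tert-butyldimethylsilyloxy)longipin-2-ene-1,9-dione
Product: 17 (7R)-7-hydroxylongipin-2-ene-1,9-dione
Conditions: HF·pyridine, pyridine, THF, 0 °C → rt
Reagents that add atoms: none
Why: Buffered acidic fluoride desilylation frees the C7 alcohol while avoiding the basic conditions that could trigger retro-aldol opening or β-elimination of the β-hydroxy ketone.

Step 14
Reactants: 17 (7R)-7-hydroxylongipin-2-ene-1,9-dione; 18 (E)-2-methylbut-2-enal
Product: 19 (7R,9R)-9-hydroxy-7-[(E)-2-methylbut-2-enoyloxy]longipin-2-en-1-one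
Conditions: 18 (5 equiv), SmI2 (0.3 equiv, premixed with 18 until decolourised), THF, −10 °C
Reagents that add atoms: none
Why: Evans–Tishchenko reaction: the samarium-bound hemiacetal formed from the C7 hydroxyl and the aldehyde delivers its hydride intramolecularly to the C9 ketone from the face that carries O7, so the C9 carbinol is set trans (1,3-anti) to C7 and the tigloyl group ends on O7 in the same step.

Step 15
Reactants: 19 (7R,9R)-9-hydroxy-7-[(E)-2-methylbut-2-enoyloxy]longipin-2-en-1-one; 20 3-methylbut-2-enoyl chloride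
Product: 21 (7R,9R)-7-[(E)-2-methylbut-2-enoyloxy]-9-(3-methylbut-2-enoyloxy)longipin-2-en-1-one (CNP0257816.1)
Conditions: 20 (3 equiv), DMAP (0.2 equiv), pyridine, CH2Cl2, 0 °C → rt
Reagents that add atoms: none
Why: DMAP-catalysed acylation of the remaining hindered C9 alcohol; pyridine is used instead of a trialkylamine so the acid chloride is not deconjugated through a vinylketene, and the trans-1,3 geometry disfavours acyl migration.

**Compound list**
1 | hex-5-en-1-ol | OCCCCC=C | starting material
2 | 3-methylbuta-1,2-diene | CC(C)=C=C | starting material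
3 | (4R)-3,3-dimethylnona-1,8-dien-4-ol | O[C@@H](C(C)(C)C=C)CCCC=C | intermediate
4 | tert-butyl{[(4R)-3,3-dimethylnona-1,8-dien-4-yl]oxy}dimethylsilane | CC(C)(C)[Si](C)(C)O[C@@H](C(C)(C)C=C)CCCC=C | intermediate
5 | tert-butyl{[(1R)-2,2-dimethylcyclohept-3-en-1-yl]oxy}dimethylsilane | CC(C)(C)[Si](C)(C)O[C@@H]1CCCC=CC1(C)C | intermediate
6 | (5R)-5-(tert-butyldimethylsilyloxy)-4,4-dimethylcyclohept-2-en-1-one | CC(C)(C)[Si](C)(C)O[C@@H]1CCC(=O)C=CC1(C)C | intermediate
7 | (E)-pent-3-en-2-one | C/C=C/C(C)=O | starting material
8 | (E)-2-(tert-butyldimethylsilyloxy)penta-1,3-diene | C=C(O[Si](C)(C)C(C)(C)C)/C=C/C | intermediate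
9 | cis-fused bicyclo[5.4.0] cycloadduct: C10 ketone, C1=C2 TBS enol ether, 7R OTBS, H4 and H5 cis and syn to O7, 3-methyl cis to C10 | CC(C)(C)[Si](C)(C)O[C@@H]1CCC(=O)[C@H]2[C@@H](C)C=C(O[Si](C)(C)C(C)(C)C)C[C@H]2C1(C)C | intermediate
10 | 10-methylene analogue of 9 (C10=CH2, C1=C2 TBS enol ether) | CC(C)(C)[Si](C)(C)O[C@@H]1CCC(=C)[C@H]2[C@@H](C)C=C(O[Si](C)(C)C(C)(C)C)C[C@H]2C1(C)C | intermediate
11 | cis-fused 7-OTBS 10-methylene ring A enone (C1 ketone, C2=C3, 3-methyl) | CC(C)(C)[Si](C)(C)O[C@@H]1CCC(=C)[C@H]2C(C)=CC(=O)C[C@H]2C1(C)C | intermediate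
12 | 9-hydroxy derivative of 11 (C9 epimers, not isolated) | CC(C)(C)[Si](C)(C)O[C@@H]1CC(O)C(=C)[C@H]2C(C)=CC(=O)C[C@H]2C1(C)C | intermediate
13 | cis-fused 7-OTBS 10-methylene-2-ene-1,9-dione | CC(C)(C)[Si](C)(C)O[C@@H]1CC(=O)C(=C)[C@H]2C(C)=CC(=O)C[C@H]2C1(C)C | intermediate
14 | C9=C10 triethylsilyl enol ether of the cis-fused 10-methyl enedione, ring A enone intact | CC(C)(C)[Si](C)(C)O[C@@H]1CC(O[Si](CC)(CC)CC)=C(C)[C@H]2C(C)=CC(=O)C[C@H]2C1(C)C | intermediate
15 | bis(triethylsilyl enol ether) of the cis-fused enedione (C9=C10; C1=C11 and C2=C3), 7R OTBS | CC(C)(C)[Si](C)(C)O[C@@H]1CC(O[Si](CC)(CC)CC)=C(C)[C@H]2C(C)=CC(O[Si](CC)(CC)CC)=C[C@H]2C1(C)C | intermediate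
16 | (7R)-7-(tert-butyldimethylsilyloxy)longipin-2-ene-1,9-dione | CC(C)(C)[Si](C)(C)O[C@@H]1CC(=O)[C@@]2(C)[C@@H]3C(=O)C=C(C)[C@H]2[C@@H]3C1(C)C | intermediate
17 | (7R)-7-hydroxylongipin-2-ene-1,9-dione | O[C@@H]1CC(=O)[C@@]2(C)[C@@H]3C(=O)C=C(C)[C@H]2[C@@H]3C1(C)C | intermediate
18 | (E)-2-methylbut-2-enal | C/C=C(\C)C=O | starting material
19 | (7R,9R)-9-hydroxy-7-[(E)-2-methylbut-2-enoyloxy]longipin-2-en-1-one | C/C=C(\C)C(=O)O[C@@H]1C[C@@H](O)[C@@]2(C)[C@@H]3C(=O)C=C(C)[C@H]2[C@@H]3C1(C)C | intermediate
20 | 3-methylbut-2-enoyl chloride | CC(C)=CC(=O)Cl | starting material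
21 | (7R,9R)-7-[(E)-2-methylbut-2-enoyloxy]-9-(3-methylbut-2-enoyloxy)longipin-2-en-1-one (CNP0257816.1) | C/C=C(\C)C(=O)O[C@@H]1C[C@@H](OC(=O)C=C(C)C)[C@@]2(C)[C@@H]3C(=O)C=C(C)[C@H]2[C@@H]3C1(C)C | target

Total step count: 15. Longest linear sequence: 14 steps (steps 1–4 and 6–15; step 5 makes the diene).

**Steps most likely to fail**

Step 12. The four-membered ring may close more slowly than the radical cation is consumed by intermolecular dimerisation, by solvent capture, or by proton loss from ring A leading on to a phenol silyl ether. The fallback makes the C10–C11 bond by a polar route, starting from 14. Kinetic deprotonation at C11 (LiN(i-Pr)2, THF, −78 °C) and oxidation of the dienolate with 2-(phenylsulfonyl)-3-phenyloxaziridine from the convex face should give the 11-hydroxy enone F1, with the hydroxyl anti to the C5–C6 bond. Mesylation (MsCl, Et3N) gives the α′-mesyloxy enone F2. Tris(dimethylamino)sulfonium difluorotrimethylsilicate (THF, −78 → 0 °C) then releases the C9 enolate regiospecifically from the silyl enol ether, and its C10 terminus displaces the mesylate at C11 with inversion. This is a 4-exo-tet enolate alkylation of the kind used to close pinane-type cyclobutanes, and it returns to the route at 16.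

Step 14. The conjugated aldehyde may form the hemiacetal and transfer hydride too slowly, leaving time for retro-aldol opening of the C7–C8 bond on the Lewis-acidic trivalent samarium alkoxide or for ketyl fragmentation of the strained 1,4-diketone by free SmI2. The fallback keeps the directed reduction but uses a saturated aldehyde whose ester can be removed under neutral conditions, starting from 17. Evans–Tishchenko reaction with pent-4-enal should give the 7-(pent-4-enoate) 9-alcohol F3. Senecioylation as in step 15 gives the mixed diester F4. Iodine in wet THF removes the pentenoate by iodolactonisation to free the C7 alcohol F5. Acylation with (E)-2-methylbut-2-enoyl chloride (DMAP, pyridine) rejoins the route at 21.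

Step 6. Shielding of C5 by the neighbouring quaternary C6 may stall the cycloaddition, and the acid may protodesilylate diene 8 instead. The fallback uses a more nucleophilic diene that needs no acid and adds the C3 methyl afterwards, starting from 6. Heating with commercial (E)-1-(dimethylamino)-3-(tert-butyldimethylsilyloxy)buta-1,3-diene (toluene, 80 °C) should give the amino silyl enol ether cycloadduct F6. Brief treatment with dilute HCl in THF removes dimethylamine and gives the ring A enone F7, with the C10 ketone kept. Me2CuLi with Me3SiCl (THF, −78 °C) adds the methyl to C3 and gives the C1=C2 trimethylsilyl enol ether F8. Methylenation with Cp2TiMe2 as in step 7 gives F9, and Saegusa–Ito oxidation as in step 8 rejoins the route at 11.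

**Further compounds**
F1 | step 12 | 11-hydroxy derivative of 14 (hydroxyl anti to the C5–C6 bond) | CC(C)(C)[Si](C)(C)O[C@@H]1CC(O[Si](CC)(CC)CC)=C(C)[C@H]2C(C)=CC(=O)[C@H](O)[C@H]2C1(C)C
F2 | step 12 | 11-methanesulfonate of F1 | CC(C)(C)[Si](C)(C)O[C@@H]1CC(O[Si](CC)(CC)CC)=C(C)[C@H]2C(C)=CC(=O)[C@H](OS(C)(=O)=O)[C@H]2C1(C)C
F3 | step 14 | (7R,9R)-9-hydroxy-7-(pent-4-enoyloxy)longipin-2-en-1-one | C=CCCC(=O)O[C@@H]1C[C@@H](O)[C@@]2(C)[C@@H]3C(=O)C=C(C)[C@H]2[C@@H]3C1(C)C
F4 | step 14 | (7R,9R)-9-(3-methylbut-2-enoyloxy)-7-(pent-4-enoyloxy)longipin-2-en-1-one | C=CCCC(=O)O[C@@H]1C[C@@H](OC(=O)C=C(C)C)[C@@]2(C)[C@@H]3C(=O)C=C(C)[C@H]2[C@@H]3C1(C)C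
F5 | step 14 | (7R,9R)-7-hydroxy-9-(3-methylbut-2-enoyloxy)longipin-2-en-1-one | O[C@@H]1C[C@@H](OC(=O)C=C(C)C)[C@@]2(C)[C@@H]3C(=O)C=C(C)[C@H]2[C@@H]3C1(C)C
F6 | step 6 | cis-fused cycloadduct with 3-dimethylamino group, C1=C2 TBS enol ether and C10 ketone | CC(C)(C)[Si](C)(C)O[C@@H]1CCC(=O)[C@H]2[C@@H](N(C)C)C=C(O[Si](C)(C)C(C)(C)C)C[C@H]2C1(C)C
F7 | step 6 | cis-fused 7-OTBS 2-ene-1,10-dione without the C3 methyl | CC(C)(C)[Si](C)(C)O[C@@H]1CCC(=O)[C@H]2C=CC(=O)C[C@H]2C1(C)C
F8 | step 6 | C1=C2 trimethylsilyl enol ether with 3-methyl trans to C10, C10 ketone | CC(C)(C)[Si](C)(C)O[C@@H]1CCC(=O)[C@H]2[C@H](C)C=C(O[Si](C)(C)C)C[C@H]2C1(C)C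
F9 | step 6 | 10-methylene analogue of F8 | CC(C)(C)[Si](C)(C)O[C@@H]1CCC(=C)[C@H]2[C@H](C)C=C(O[Si](C)(C)C)C[C@H]2C1(C)C
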